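**Plan**

1. Numbering used throughout: ring A is C1–C5 plus C10 (C4 carries the gem-dimethyl group); the arm C6–C7–C8(=O)–CH3 sits on C5; the ketone C9 sits on C10; the chain is C11–C15 with the methyl on C13; the glycerol is on the C15 carboxyl. Salen is the dianion of N,N′-bis(3,5-di-tert-butylsalicylidene)-trans-cyclohexane-1,2-diamine.
2. Retrosynthetic cuts, in order: the glycerol C–O bond to the C15 carboxylate (epoxide opening); C9–C11 (acyl chloride plus alkylzinc); the two C4–CH3 bonds and the C3 oxygen; last, C1–C10 and C4–C5 of ring A by a [4+2] cycloaddition.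
3. Enabling feature: C10 (CH3, C9) and C5 (H, C6) are the α- and β-carbons of an E-2-methyl-2-enal with C9 trans to C6, and C1–C4 are the four carbons of a 1-amino-3-siloxybutadiene whose oxygen lands on C3, next to C4.
4. Forward: enal 5 and carbamate diene 10 close ring A (11, step 7); the enone 13 is released, C4 is dimethylated, the ring is saturated and C3 deoxygenated; acid 23 is joined to the zinc reagent of 26; acid 30 opens (S)-glycidyl acetate to give the target.
5. Stereochemistry: C5 and C10 get their absolute configuration from the chiral chromium–salen Lewis acid and their relative configuration from the E-alkene; C13 comes from (R)-3-methylglutaric acid monomethyl ester; glycerol C2 comes from (R)-glycidol.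
6. The diene carries an N-benzyl-N-methoxycarbonyl group, because a free dialkylamino diene reacts without the catalyst and binds Lewis acids.

Key step: step 7

Assumption: the (S,S)-configured chromium–salen catalyst is taken to expose the enal face that leads to the (1R,5R,6S) adduct 11; if a first run shows the opposite sense, the equally available (R,R)-catalyst is used and nothing else changes.

**Route**

Step 1
Reactants: 1 ethyl levulinate
Product: 2 ethyl 3-(2-methyl-1,3-dioxolan-2-yl)propanoate
Conditions: HOCH2CH2OH, p-TsOH (cat.), toluene, reflux, Dean–Stark trap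
Reagents that add atoms: ethylene glycol, OCCO
Why: Acid-catalysed ketalisation with azeotropic removal of water should protect the ketone as a 1,3-dioxolane that tolerates the hydride, enolate and hydrazine chemistry ahead.

Step 2
Reactants: 2 ethyl 3-(2-methyl-1,3-dioxolan-2-yl)propanoate
Product: 3 3-(2-methyl-1,3-dioxolan-2-yl)propanal
Conditions: iBu2AlH (1.05 equiv), CH2Cl2, −78 °C; Rochelle salt work-up
Reagents that add atoms: none
Why: Partial ester reduction with iBu2AlH at −78 °C should stop at the aldehyde, because the tetrahedral aluminium hemiacetal does not collapse before the quench.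

Step 3
Reactants: 3 3-(2-methyl-1,3-dioxolan-2-yl)propanal; 4 2-(triphenylphosphoranylidene)propanal
Product: 5 (2E)-2-methyl-5-(2-methyl-1,3-dioxolan-2-yl)pent-2-enal
Conditions: toluene, 80 °C
Reagents that add atoms: none
Why: A Wittig reaction with a formyl-stabilised ylide is E-selective, and the conjugated product is a much poorer electrophile than 3, so a second olefination should be slow.

Step 4
Reactants: 6 (3E)-4-methoxybut-3-en-2-one; 7 benzylamine
Product: 8 (3Z)-4-(benzylamino)but-3-en-2-one
Conditions: CH2Cl2, 0 °C → rt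
Reagents that add atoms: none
Why: Addition–elimination of the amine at the β-methoxy enone should give the hydrogen-bonded Z vinylogous amide.

Step 5
Reactants: 8 (3Z)-4-(benzylamino)but-3-en-2-one
Product: 9 methyl benzyl[(1E)-3-oxobut-1-en-1-yl]carbamate
Conditions: NaN(SiMe3)2, THF, −78 °C; ClCO2Me, −78 → 0 °C
Reagents that add atoms: methyl chloroformate, COC(=O)Cl
Why: N-Acylation of the sodium salt of the vinylogous amide should give the vinylogous carbamate, which relaxes to the E alkene once the N–H···O hydrogen bond is gone.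

Step 6
Reactants: 9 methyl benzyl[(1E)-3-oxobut-1-en-1-yl]carbamate
Product: 10 methyl benzyl[(1E)-3-(tert-butyldimethylsilyloxy)buta-1,3-dien-1-yl]carbamate
Conditions: KN(SiMe3)2, THF, −78 °C; tBuMe2SiCl, −78 °C → rt
Reagents that add atoms: tert-butyldimethylsilyl chloride, CC(C)(C)[Si](C)(C)Cl
Why: Kinetic deprotonation of the methyl ketone and O-silylation of the potassium enolate (silyl enol ether formation) should give the 1-amino-3-siloxy diene with the E enamide geometry kept.

Step 7
Reactants: 5 (2E)-2-methyl-5-(2-methyl-1,3-dioxolan-2-yl)pent-2-enal; 10 methyl benzyl[(1E)-3-(tert-butyldimethylsilyloxy)buta-1,3-dien-1-yl]carbamate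
Product: 11 methyl benzyl{(1R,5R,6S)-3-(tert-butyldimethylsilyloxy)-6-formyl-6-methyl-5-[2-(2-methyl-1,3-dioxolan-2-yl)ethyl]cyclohex-2-en-1-yl}carbamate
Conditions: (S,S)-[Cr(salen)]SbF6 (10 mol%, preformed), 4 Å molecular sieves, CH2Cl2, −40 → 0 °C; chromatography on Et3N-deactivated silica
Reagents that add atoms: none
Why: Proposed new method: the cationic trivalent chromium centre binds the formyl oxygen of 5 and lowers its LUMO, and diene 10 adds in a concerted, asynchronous [4+2] cycloaddition whose closest known relative is the [Cr(salen)]SbF6-catalysed Diels–Alder reaction of such carbamate dienes with α-substituted acroleins, extended here to an α-methyl-β-alkyl enal whose β-substituent lowers reactivity without changing the mechanism. Ring A is closed by this intermolecular [4+2] cycloaddition, which forms the C1–C10 and C4–C5 bonds in one event. The relative configuration of C10 and C5 follows from suprafacial addition to the E-alkene, so the formyl carbon C9 ends trans to the arm and the methyl cis to it. The absolute configuration of both centres is set by the chiral salen ligand, which blocks one face of the coordinated enal. The C1 centre follows from the endo approach and is erased in step 8, so endo/exo control is not critical. The step needs regioselectivity, which the diene secures because its amino and siloxy donors both raise the HOMO coefficient at the unsubstituted CH2 terminus, and this terminus bonds to the electrophilic β-carbon C5 of the enal.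

Step 8
Reactants: 11 the cycloadduct
Product: 13 (4S,5R)-4-(hydroxymethyl)-4-methyl-5-[2-(2-methyl-1,3-dioxolan-2-yl)ethyl]cyclohex-2-en-1-one, via amino alcohol 12 (not isolated)
Conditions: LiAlH4, THF, 0 °C → reflux, aqueous NaOH work-up; then 0.1 M HCl, THF–H2O, 0 °C
Reagents that add atoms: none
Why: LiAlH4 should reduce the aldehyde to the alcohol and the methyl carbamate to an N-methyl amine, after which cold dilute acid hydrolyses the silyl enol ether and expels the protonated amine by β-elimination to the enone, the dioxolane hydrolysing much more slowly and C5 and C10 staying untouched.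

Step 9
Reactants: 13 the hydroxymethyl enone
Product: 14 (4S,5R)-4-[(benzyloxy)methyl]-4-methyl-5-[2-(2-methyl-1,3-dioxolan-2-yl)ethyl]cyclohex-2-en-1-one
Conditions: BnOC(=NH)CCl3, CF3SO3H (cat.), CH2Cl2–cyclohexane, 0 °C → rt
Reagents that add atoms: benzyl 2,2,2-trichloroacetimidate, N=C(OCc1ccccc1)C(Cl)(Cl)Cl
Why: Acid-catalysed O-benzylation with a trichloroacetimidate avoids an alkoxide, which could fragment by vinylogous retro-aldol loss of formaldehyde, and the anhydrous catalytic acid should leave the dioxolane alone.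

Step 10
Reactants: 14 the benzyl ether enone
Product: 16 (4R,5S)-4-[(benzyloxy)methyl]-4,6,6-trimethyl-5-[2-(2-methyl-1,3-dioxolan-2-yl)ethyl]cyclohex-2-en-1-one, via monomethyl enone 15 (not isolated)
Conditions: LiN(iPr)2, THF, −78 °C, then MeI, → 0 °C; second cycle LiN(iPr)2, MeI, DMPU, −78 °C → rt
Reagents that add atoms: iodomethane, CI
Why: Enolate alkylation can occur only at C4, since C2 is vinylic and C10 quaternary, so two rounds of base and MeI should build the gem-dimethyl group there, and the configuration of the first methylation is irrelevant (the descriptor changes are due to priority rules only).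

Step 11
Reactants: 16 the dimethylated enone
Product: 18 (3S,4R)-4-(hydroxymethyl)-2,2,4-trimethyl-3-[2-(2-methyl-1,3-dioxolan-2-yl)ethyl]cyclohexan-1-one, via saturated benzyl ether 17 (not isolated)
Conditions: H2 (1 atm), 10% Pd/C, EtOAc–EtOH, rt
Reagents that add atoms: none
Why: Heterogeneous hydrogenation should saturate the cis-disubstituted C1–C2 alkene and then hydrogenolyse the benzyl ether, while the ketone and the dioxolane are inert under neutral conditions and no stereocentre is formed.

Step 12
Reactants: 18 the hydroxy ketone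
Product: 21 4-[(1R,2R)-2-(hydroxymethyl)-2,6,6-trimethylcyclohexyl]butan-2-one, via hydrazone 19 (not isolated), via ketal alcohol 20 (not isolated)
Conditions: N2H4·H2O, KOH, diethylene glycol, 130 °C then 200 °C; then 2 M HCl, THF–H2O, rt
Reagents that add atoms: water, O
Why: Wolff–Kishner reduction should remove the C3 carbonyl, as it does for 4,4-dimethyl-3-keto terpenoids, with the free alcohol and the base-stable dioxolane as spectators, and the acidic second stage then hydrolyses the ketal, which is no longer needed.

Step 13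
Reactants: 21 the keto alcohol
Product: 23 (1R,2R)-1,3,3-trimethyl-2-(3-oxobutyl)cyclohexane-1-carboxylic acid, via keto aldehyde 22 (not isolated)
Conditions: CrO3, H2SO4, H2O–acetone, 0 °C → rt
Reagents that add atoms: water, O
Why: Jones oxidation should take the neopentyl primary alcohol through the aldehyde hydrate to the acid, the quaternary α-carbon being unable to epimerise and the methyl ketone being inert.

Step 14
Reactants: 24 (3R)-5-methoxy-3-methyl-5-oxopentanoic acid [(R)-3-methylglutaric acid monomethyl ester]
Product: 25 methyl (3R)-5-hydroxy-3-methylpentanoate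
Conditions: BH3·SMe2, THF, −10 °C → rt; neutral aqueous work-up
Reagents that add atoms: none
Why: Borane reduces a carboxylic acid far faster than an ester, so only the free carboxyl should become CH2OH, and the stereocentre of the commercial half-ester is not touched.

Step 15
Reactants: 25 methyl (3R)-5-hydroxy-3-methylpentanoate
Product: 26 methyl (3S)-5-iodo-3-methylpentanoate
Conditions: I2, PPh3, imidazole, CH2Cl2, 0 °C → rt
Reagents that add atoms: iodine, II
Why: Appel-type iodination should replace the primary hydroxyl by SN2 at CH2 and, run without delay, forestall lactonisation of the hydroxy ester (the descriptor changes by priority rules only).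

Step 16
Reactants: 23 the keto acid; 26 methyl (3S)-5-iodo-3-methylpentanoate
Product: 29 methyl (3R)-3-methyl-6-oxo-6-[(1R,2R)-1,3,3-trimethyl-2-(3-oxobutyl)cyclohexyl]hexanoate, via acid chloride 27 (not isolated), via alkylzinc iodide 28 (not isolated)
Conditions: 23 with (COCl)2, DMF (cat.), CH2Cl2, 0 °C → rt, evaporate; 26 with Zn dust (activated by BrCH2CH2Br and Me3SiCl), THF, 40 °C; combine with Pd(PPh3)4 (5 mol%), THF, 0 °C → rt
Reagents that add atoms: none
Why: In this Negishi acylation zinc inserts into the primary C–I bond without touching the ester, and zerovalent palladium joins the alkylzinc to the acid chloride by oxidative addition, transmetalation and reductive elimination, which should form the C9 ketone directly while the alkylzinc ignores the methyl ketone and the ester.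

Step 17
Reactants: 29 the diketo ester
Product: 30 (3R)-3-methyl-6-oxo-6-[(1R,2R)-1,3,3-trimethyl-2-(3-oxobutyl)cyclohexyl]hexanoic acid
Conditions: LiOH·H2O, THF–H2O, 0 °C; 1 M HCl to pH 3
Reagents that add atoms: lithium hydroxide, [Li+].[OH-]
Why: Saponification of the unhindered methyl ester at 0 °C should be faster than any aldol reaction onto the hindered C9 ketone, and no stereocentre lies α to a carbonyl.

Step 18
Reactants: 31 (R)-glycidol
Product: 32 (S)-glycidyl acetate
Conditions: Ac2O, Et3N, DMAP (cat.), CH2Cl2, 0 °C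
Reagents that add atoms: acetic anhydride, CC(=O)OC(C)=O
Why: Acylation of the primary alcohol under amine base should leave the epoxide and its stereocentre untouched (R becomes S by priority rules only).

Step 19
Reactants: 30 the diketo acid; 32 (S)-glycidyl acetate
Product: 33 (2R)-3-(acetyloxy)-2-hydroxypropyl (3R)-3-methyl-6-oxo-6-[(1R,2R)-1,3,3-trimethyl-2-(3-oxobutyl)cyclohexyl]hexanoate (CNP0140002.1)
Conditions: (S,S)-Co(salen) (5 mol%, divalent cobalt precatalyst oxidised by air in the presence of the acid), iPr2NEt (1 equiv), tert-butyl methyl ether, rt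
Reagents that add atoms: none
Why: In this cobalt–salen-catalysed ring opening of a terminal epoxide by a carboxylic acid, the trivalent cobalt carboxylate formed in the flask should deliver the carboxylate of 30 to the unsubstituted epoxide carbon, so the glycerol C2 centre is not a reacting centre and its hydroxyl appears unprotected under conditions too mild for acyl migration.

**Compound list**

1 | ethyl levulinate | CCOC(=O)CCC(C)=O | starting material
2 | ethyl 3-(2-methyl-1,3-dioxolan-2-yl)propanoate | CCOC(=O)CCC1(C)OCCO1 | intermediate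
3 | 3-(2-methyl-1,3-dioxolan-2-yl)propanal | O=CCCC1(C)OCCO1 | intermediate
4 | 2-(triphenylphosphoranylidene)propanal | CC(C=O)=P(c1ccccc1)(c1ccccc1)c1ccccc1 | starting material
5 | (2E)-2-methyl-5-(2-methyl-1,3-dioxolan-2-yl)pent-2-enal | O=C/C(C)=C/CCC1(C)OCCO1 | intermediate
6 | (3E)-4-methoxybut-3-en-2-one | CO/C=C/C(C)=O | starting material
7 | benzylamine | NCc1ccccc1 | starting material
8 | (3Z)-4-(benzylamino)but-3-en-2-one | CC(=O)/C=C\NCc1ccccc1 | intermediate
9 | methyl benzyl[(1E)-3-oxobut-1-en-1-yl]carbamate | CC(=O)/C=C/N(Cc1ccccc1)C(=O)OC | intermediate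
10 | methyl benzyl[(1E)-3-(tert-butyldimethylsilyloxy)buta-1,3-dien-1-yl]carbamate | C=C(O[Si](C)(C)C(C)(C)C)/C=C/N(Cc1ccccc1)C(=O)OC | intermediate
11 | methyl benzyl{(1R,5R,6S)-3-(tert-butyldimethylsilyloxy)-6-formyl-6-methyl-5-[2-(2-methyl-1,3-dioxolan-2-yl)ethyl]cyclohex-2-en-1-yl}carbamate (endo adduct, N cis to CHO, CHO trans to the arm) | CC1(CC[C@@H]2CC(O[Si](C)(C)C(C)(C)C)=C[C@@H](N(Cc3ccccc3)C(=O)OC)[C@@]2(C)C=O)OCCO1 | intermediate
12 | {(1S,2R,6R)-2-[benzyl(methyl)amino]-4-(tert-butyldimethylsilyloxy)-1-methyl-6-[2-(2-methyl-1,3-dioxolan-2-yl)ethyl]cyclohex-3-en-1-yl}methanol | CC1(CC[C@@H]2CC(O[Si](C)(C)C(C)(C)C)=C[C@@H](N(C)Cc3ccccc3)[C@@]2(C)CO)OCCO1 | intermediate (not isolated)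
13 | (4S,5R)-4-(hydroxymethyl)-4-methyl-5-[2-(2-methyl-1,3-dioxolan-2-yl)ethyl]cyclohex-2-en-1-one | CC1(CC[C@@H]2CC(=O)C=C[C@@]2(C)CO)OCCO1 | intermediate
14 | (4S,5R)-4-[(benzyloxy)methyl]-4-methyl-5-[2-(2-methyl-1,3-dioxolan-2-yl)ethyl]cyclohex-2-en-1-one | CC1(CC[C@@H]2CC(=O)C=C[C@@]2(C)COCc3ccccc3)OCCO1 | intermediate
15 | (4R,5R)-4-[(benzyloxy)methyl]-4,6-dimethyl-5-[2-(2-methyl-1,3-dioxolan-2-yl)ethyl]cyclohex-2-en-1-one (C6 epimers) | CC1(CC[C@@H]2C(C)C(=O)C=C[C@@]2(C)COCc3ccccc3)OCCO1 | intermediate (not isolated)
16 | (4R,5S)-4-[(benzyloxy)methyl]-4,6,6-trimethyl-5-[2-(2-methyl-1,3-dioxolan-2-yl)ethyl]cyclohex-2-en-1-one | CC1(CC[C@@H]2C(C)(C)C(=O)C=C[C@@]2(C)COCc3ccccc3)OCCO1 | intermediate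
17 | (3S,4R)-4-[(benzyloxy)methyl]-2,2,4-trimethyl-3-[2-(2-methyl-1,3-dioxolan-2-yl)ethyl]cyclohexan-1-one | CC1(CC[C@@H]2C(C)(C)C(=O)CC[C@@]2(C)COCc3ccccc3)OCCO1 | intermediate (not isolated)
18 | (3S,4R)-4-(hydroxymethyl)-2,2,4-trimethyl-3-[2-(2-methyl-1,3-dioxolan-2-yl)ethyl]cyclohexan-1-one | CC1(CC[C@@H]2C(C)(C)C(=O)CC[C@@]2(C)CO)OCCO1 | intermediate
19 | hydrazone of 18 | CC1(CC[C@@H]2C(C)(C)C(=NN)CC[C@@]2(C)CO)OCCO1 | intermediate (not isolated)
20 | {(1R,2R)-1,3,3-trimethyl-2-[2-(2-methyl-1,3-dioxolan-2-yl)ethyl]cyclohexyl}methanol | CC1(CC[C@@H]2C(C)(C)CCC[C@@]2(C)CO)OCCO1 | intermediate (not isolated)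
21 | 4-[(1R,2R)-2-(hydroxymethyl)-2,6,6-trimethylcyclohexyl]butan-2-one | CC(=O)CC[C@@H]1C(C)(C)CCC[C@@]1(C)CO | intermediate
22 | (1R,2R)-1,3,3-trimethyl-2-(3-oxobutyl)cyclohexane-1-carbaldehyde | CC(=O)CC[C@@H]1C(C)(C)CCC[C@@]1(C)C=O | intermediate (not isolated)
23 | (1R,2R)-1,3,3-trimethyl-2-(3-oxobutyl)cyclohexane-1-carboxylic acid | CC(=O)CC[C@@H]1C(C)(C)CCC[C@@]1(C)C(=O)O | intermediate
24 | (3R)-5-methoxy-3-methyl-5-oxopentanoic acid | COC(=O)C[C@H](C)CC(=O)O | starting material
25 | methyl (3R)-5-hydroxy-3-methylpentanoate | COC(=O)C[C@H](C)CCO | intermediate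
26 | methyl (3S)-5-iodo-3-methylpentanoate | COC(=O)C[C@H](C)CCI | intermediate
27 | (1R,2R)-1,3,3-trimethyl-2-(3-oxobutyl)cyclohexane-1-carbonyl chloride | CC(=O)CC[C@@H]1C(C)(C)CCC[C@@]1(C)C(=O)Cl | intermediate (not isolated)
28 | [(3S)-5-methoxy-3-methyl-5-oxopentyl]zinc iodide | COC(=O)C[C@H](C)CC[Zn]I | intermediate (not isolated)
29 | methyl (3R)-3-methyl-6-oxo-6-[(1R,2R)-1,3,3-trimethyl-2-(3-oxobutyl)cyclohexyl]hexanoate | CC(=O)CC[C@@H]1C(C)(C)CCC[C@@]1(C)C(=O)CC[C@@H](C)CC(=O)OC | intermediate
30 | (3R)-3-methyl-6-oxo-6-[(1R,2R)-1,3,3-trimethyl-2-(3-oxobutyl)cyclohexyl]hexanoic acid | CC(=O)CC[C@@H]1C(C)(C)CCC[C@@]1(C)C(=O)CC[C@@H](C)CC(=O)O | intermediate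
31 | (R)-glycidol, (2R)-oxiran-2-ylmethanol | OC[C@@H]1CO1 | starting material
32 | (S)-glycidyl acetate, (2S)-oxiran-2-ylmethyl acetate | CC(=O)OC[C@@H]1CO1 | intermediate
33 | (2R)-3-(acetyloxy)-2-hydroxypropyl (3R)-3-methyl-6-oxo-6-[(1R,2R)-1,3,3-trimethyl-2-(3-oxobutyl)cyclohexyl]hexanoate | CC(=O)CC[C@@H]1C(C)(C)CCC[C@@]1(C)C(=O)CC[C@@H](C)CC(=O)OC[C@H](O)COC(C)=O | target

**Step count and risks**

Total: 19 steps. Longest linear sequence: 13 steps (1, 2, 3, 7, 8, 9, 10, 11, 12, 13, 16, 17, 19).

Risk 1, step 7 (bears the label). The β-alkyl group slows the dienophile, so the cycloaddition may stall while the diene decomposes, or the catalyst may discriminate the enal faces poorly. The fallback sets out from 5 and comes back at 13, using known chemistry. Enal 5 is heated without catalyst (toluene, 60–80 °C) with commercial 1-dimethylamino-3-(tert-butyldimethylsilyloxy)buta-1,3-diene, the most reactive diene of this family, to give the racemic endo cycloadduct F1. LiAlH4 in Et2O at 0 °C reduces the formyl group to the racemic amino alcohol F2, and 0.1 M HCl in THF–H2O at 0 °C releases the racemic hydroxymethyl enone F3. Preparative chromatography on a chiral stationary phase (amylose carbamate phase, supercritical CO2–MeOH) separates the enantiomers; the (4S,5R)-enantiomer is 13 and the route resumes at step 9.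

Risk 2, step 16. Transmetalation and reductive elimination at the hindered acyl–palladium species may be slow, so that decarbonylation or protonation of the zinc reagent takes over. The fallback sets out from 21 and comes back at 29. Alcohol 21 is oxidised with Dess–Martin periodinane (NaHCO3, CH2Cl2) to the keto aldehyde 22, here isolated. Iodide 26 is added to 22 in a Nozaki–Hiyama–Kishi-type reaction (CrCl2, catalytic cobalt phthalocyanine Co(C32H16N8), DMF, rt), in which the alkylchromium species adds to the aldehyde and leaves ketone and ester alone, giving the secondary alcohol F4 as a mixture of C9 epimers. A second Dess–Martin oxidation converts both epimers into 29.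

Risk 3, step 19. The epoxide opening may be incomplete or regiochemically unclean, or acetyl and acyl groups may migrate across the new secondary hydroxyl. The fallback sets out from 30 and comes back at 33, building the glyceride with a protecting group instead. Acid 30 is esterified with (S)-solketal (EDC·HCl, DMAP, CH2Cl2) to the solketal ester F5. The acetonide is removed with 80% aqueous AcOH at 40 °C to give the monoacylglycerol F6. Acetyl chloride with 2,4,6-collidine in CH2Cl2 at −78 °C then acetylates only the primary hydroxyl to give 33.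

**Further compounds**

F1 | step 7 | rac-(1S,2R,6R)-4-(tert-butyldimethylsilyloxy)-2-(dimethylamino)-1-methyl-6-[2-(2-methyl-1,3-dioxolan-2-yl)ethyl]cyclohex-3-ene-1-carbaldehyde (racemate, one enantiomer drawn) | CC1(CC[C@@H]2CC(O[Si](C)(C)C(C)(C)C)=C[C@@H](N(C)C)[C@@]2(C)C=O)OCCO1
F2 | step 7 | rac-{(1S,2R,6R)-4-(tert-butyldimethylsilyloxy)-2-(dimethylamino)-1-methyl-6-[2-(2-methyl-1,3-dioxolan-2-yl)ethyl]cyclohex-3-en-1-yl}methanol (racemate, one enantiomer drawn) | CC1(CC[C@@H]2CC(O[Si](C)(C)C(C)(C)C)=C[C@@H](N(C)C)[C@@]2(C)CO)OCCO1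
F3 | step 7 | rac-(4S,5R)-4-(hydroxymethyl)-4-methyl-5-[2-(2-methyl-1,3-dioxolan-2-yl)ethyl]cyclohex-2-en-1-one (racemate of 13, one enantiomer drawn) | CC1(CC[C@@H]2CC(=O)C=C[C@@]2(C)CO)OCCO1
F4 | step 16 | methyl (3R,6RS)-6-hydroxy-3-methyl-6-[(1R,2R)-1,3,3-trimethyl-2-(3-oxobutyl)cyclohexyl]hexanoate | CC(=O)CC[C@@H]1C(C)(C)CCC[C@@]1(C)C(O)CC[C@@H](C)CC(=O)OC
F5 | step 19 | [(4R)-2,2-dimethyl-1,3-dioxolan-4-yl]methyl (3R)-3-methyl-6-oxo-6-[(1R,2R)-1,3,3-trimethyl-2-(3-oxobutyl)cyclohexyl]hexanoate | CC(=O)CC[C@@H]1C(C)(C)CCC[C@@]1(C)C(=O)CC[C@@H](C)CC(=O)OC[C@H]2COC(C)(C)O2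
F6 | step 19 | (2R)-2,3-dihydroxypropyl (3R)-3-methyl-6-oxo-6-[(1R,2R)-1,3,3-trimethyl-2-(3-oxobutyl)cyclohexyl]hexanoate | CC(=O)CC[C@@H]1C(C)(C)CCC[C@@]1(C)C(=O)CC[C@@H](C)CC(=O)OC[C@H](O)CO
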